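**Plan**

- Retrosynthesis: the four phenols are unmasked last. Both aryl ether bonds O1–C8a and O1''–C8a'' (flavanone numbering) are cut in one operation, then both C4–C4a aryl ketone bonds. This leads to a cis-fused dilactone, which is cut at the two C2–C3 aldol bonds to a succinyl bis-imide.
- Forward: the C4–C3–C3''–C4'' succinyl backbone comes first. Two anti-aldols add C2/C2'' with their aryl groups. Two γ-lactone rings (a 3,7-dioxabicyclo[3.3.0]octane-4,8-dione) then store the stereotetrad and release the auxiliaries. Two 2-fluoroaryl ketones bring in rings A, both pyranone rings C close together, and debenzylation finishes.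
- Enabling feature: in each half the C4 ketone sits ortho to C8a of ring A and makes a C8a–F bond an SNAr site, while O1 is carried by the benzylic carbon C2, 1,3 to that ketone. The same O1 is 1,4 to the C4'' carbonyl of the other half, so the two future pyran oxygens first serve as the ring oxygens of a rigid dilactone and are then passed from acyl carbon to aryl carbon.
- Stereochemistry: all four centers come from the (R)-4-benzyl-oxazolidinone auxiliaries in a twofold magnesium-catalysed anti-aldol. They are locked in the bicycle and are not touched by the ring closures; 2,3-trans is also the thermodynamic arrangement.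

Key step: step 5

Assumption: CIP analysis of the given SMILES gives (2R,3S,2''R,3''S), the C2-symmetric isomer with both flavanone units 2,3-trans. Compound 11 is a ring–chain tautomer mixture and is listed as its bis-lactol form.

**Route**

Step 1
Reactants: 1 succinyl chloride; 2 (R)-4-benzyl-1,3-oxazolidin-2-one (2 equiv)
Product: 3 1,4-bis[(4R)-4-benzyl-2-oxo-1,3-oxazolidin-3-yl]butane-1,4-dione
Conditions: 2, n-BuLi, THF, −78 °C; then 1, −78 → 0 °C
Reagents that add atoms: none
Why: N-acylation of the lithiated oxazolidinone by the diacid chloride (Evans acylation) at both ends should give the C2-symmetric bis-imide; no stereocenter is formed.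

Step 2
Reactants: 3 bis-imide; 4 4-(benzyloxy)benzaldehyde (2.5 equiv)
Product: 5 (2S,3S)-2,3-bis{(R)-[4-(benzyloxy)phenyl][(trimethylsilyl)oxy]methyl}-1,4-bis[(4R)-4-benzyl-2-oxo-1,3-oxazolidin-3-yl]butane-1,4-dione
Conditions: MgCl2 (20 mol%), NaSbF6 (60 mol%), Et3N, TMSCl, EtOAc, 23 °C
Reagents that add atoms: chlorotrimethylsilane, C[Si](C)(C)Cl
Why: Evans magnesium halide-catalysed direct anti-aldol of an N-acyloxazolidinone with a non-enolisable aromatic aldehyde, run once on each half; Et3N enolises the MgCl2-chelated imide to the chelated (Z)-enolate, the aldehyde attacks the face away from the auxiliary benzyl group through a boat-like transition state, and TMSCl traps the aldolate and turns the metal over, so each (R)-auxiliary should set its own α/β pair anti (α-S, β-R).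

Step 3
Reactants: 5 bis-TMS ether
Product: 8 (1S,2R,5S,6R)-2,6-bis[4-(benzyloxy)phenyl]-3,7-dioxabicyclo[3.3.0]octane-4,8-dione, via diol bis-imide 6 (not isolated), via mono-lactone 7 (not isolated)
Conditions: AcOH–THF–H2O, 0 °C; then Et3N, DMAP (cat.), CH2Cl2, 23 °C
Reagents that add atoms: none
Why: Mild hydrolysis of the TMS ethers is followed by intramolecular acyl transfer, in which each hydroxyl attacks the exocyclic imide carbonyl of the other half (5-exo-trig) and expels the oxazolidinone; no stereocenter is touched, and the cis-fused bicycle locks both bridgehead α-carbons against epimerisation.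

Step 4
Reactants: 8 dilactone; 9 4-(benzyloxy)-1-bromo-2-fluorobenzene (2.1 equiv)
Product: 11 (1S,2R,5S,6R)-2,6-bis[4-(benzyloxy)phenyl]-4,8-bis[4-(benzyloxy)-2-fluorophenyl]-3,7-dioxabicyclo[3.3.0]octane-4,8-diol (anomer mixture; used crude), via aryllithium 10 (not isolated)
Conditions: 9, n-BuLi, THF, −78 °C; then 8, −78 °C; AcOH, −78 °C
Reagents that add atoms: none
Why: Bromine–lithium exchange and single addition of the aryllithium to each lactone carbonyl from the convex face; the tetrahedral lithium lactolate should persist at −78 °C (as in C-aryl glycoside synthesis from sugar lactones), which prevents a second addition, and the ortho-fluoro aryllithium should not lose LiF at this temperature.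

Step 5
Reactants: 11 bis-lactol
Product: 14 (2R,2'R,3S,3'S)-7,7'-bis(benzyloxy)-2,2'-bis[4-(benzyloxy)phenyl]-[3,3'-bichromane]-4,4'-dione, via open-chain diol diketone 12 (not isolated), via half-closed hydroxy ketone 13 (not isolated)
Conditions: KN(SiMe3)2 (2.05 equiv), THF, −78 → 0 °C; pH 7 buffer
Reagents that add atoms: none
Why: The base deprotonates the hydroxyls of 11; each lactolate ring-opens to an aryl ketone and a C2 alkoxide, which adds to the fluorine-bearing ring A carbon ortho to its own C4 carbonyl to give a Meisenheimer anion (charge relayed through C4a onto the C4 oxygen) that expels fluoride, and the sequence repeats in the second half through 12 and 13. The closest known reaction type is the intramolecular SNAr O-arylation ortho to an aryl ketone used to make chromones, xanthones and 4-quinolones from 2-fluoroaryl ketones. Both pyranone rings close in the six-membered mode at a trigonal aromatic carbon (6-exo with respect to the C8a–C8 π bond, while the C8a–C4a bond that relays the charge lies inside the new ring), and two five-membered lactol rings are exchanged for two six-membered rings. No new stereocenter is created: C2 and C2'' keep their configuration because their C–O bonds are never broken (the oxygen is the nucleophile), and C3 and C3'' already hold the trans, diequatorial arrangement that is also the thermodynamic one, so transient enolisation cannot lead away from it. The step needs six-ring attack on the proximal ring A to outrun seven-ring attack on the distal fluoroarene, retro-aldol cleavage of the β-alkoxy ketone and E1cB reopening of the product; the 1,3-relation of O1 to C4 should secure the ring size, the lactolate resting state and low temperature should limit the free β-alkoxide, and one equivalent of base per ring is consumed as KF so that none remains to open the flavanone.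

Step 6
Reactants: 14 tetrabenzyl ether
Product: 15 (2R,2'R,3S,3'S)-7,7'-dihydroxy-2,2'-bis(4-hydroxyphenyl)-[3,3'-bichromane]-4,4'-dione (target)
Conditions: H2 (1 atm), 10% Pd/C, EtOAc–MeOH, 23 °C
Reagents that add atoms: none
Why: Hydrogenolysis of the four benzyl aryl ethers under neutral conditions; the aryl ketones and the C2–O1 bonds should survive at ambient pressure with the reaction stopped at full debenzylation, and no stereocenter is affected.

**Compound list**

1 | succinyl chloride | ClC(=O)CCC(=O)Cl | starting material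
2 | (R)-4-benzyl-1,3-oxazolidin-2-one | O=C1N[C@H](Cc2ccccc2)CO1 | starting material
3 | 1,4-bis[(4R)-4-benzyl-2-oxo-1,3-oxazolidin-3-yl]butane-1,4-dione | O=C(CCC(=O)N1[C@H](Cc2ccccc2)COC1=O)N1[C@H](Cc2ccccc2)COC1=O | intermediate
4 | 4-(benzyloxy)benzaldehyde | O=Cc1ccc(OCc2ccccc2)cc1 | starting material
5 | (2S,3S)-2,3-bis{(R)-[4-(benzyloxy)phenyl][(trimethylsilyl)oxy]methyl}-1,4-bis[(4R)-4-benzyl-2-oxo-1,3-oxazolidin-3-yl]butane-1,4-dione (anti,anti bis-aldol, bis-TMS ether) | C[Si](C)(C)O[C@@H](c1ccc(OCc2ccccc2)cc1)[C@@H](C(=O)N1[C@H](Cc2ccccc2)COC1=O)[C@@H]([C@@H](O[Si](C)(C)C)c1ccc(OCc2ccccc2)cc1)C(=O)N1[C@H](Cc2ccccc2)COC1=O | intermediate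
6 | (2S,3S)-2,3-bis{(R)-[4-(benzyloxy)phenyl](hydroxy)methyl}-1,4-bis[(4R)-4-benzyl-2-oxo-1,3-oxazolidin-3-yl]butane-1,4-dione (diol bis-imide) | O[C@@H](c1ccc(OCc2ccccc2)cc1)[C@@H](C(=O)N1[C@H](Cc2ccccc2)COC1=O)[C@@H]([C@@H](O)c1ccc(OCc2ccccc2)cc1)C(=O)N1[C@H](Cc2ccccc2)COC1=O | intermediate
7 | (4R)-4-benzyl-3-{(2R,3S,4S)-2-[4-(benzyloxy)phenyl]-4-{(R)-[4-(benzyloxy)phenyl](hydroxy)methyl}-5-oxooxolane-3-carbonyl}-1,3-oxazolidin-2-one (mono-lactone) | O1[C@@H](c2ccc(OCc3ccccc3)cc2)[C@@H](C(=O)N4[C@H](Cc5ccccc5)COC4=O)[C@@H]([C@@H](O)c6ccc(OCc7ccccc7)cc6)C1=O | intermediate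
8 | (1S,2R,5S,6R)-2,6-bis[4-(benzyloxy)phenyl]-3,7-dioxabicyclo[3.3.0]octane-4,8-dione (cis-fused, both aryl groups endo) | O1[C@@H](c2ccc(OCc3ccccc3)cc2)[C@H]4C(=O)O[C@@H](c5ccc(OCc6ccccc6)cc5)[C@H]4C1=O | intermediate
9 | 4-(benzyloxy)-1-bromo-2-fluorobenzene | Brc1ccc(OCc2ccccc2)cc1F | starting material
10 | [4-(benzyloxy)-2-fluorophenyl]lithium | [Li]c1ccc(OCc2ccccc2)cc1F | intermediate
11 | (1S,2R,5S,6R)-2,6-bis[4-(benzyloxy)phenyl]-4,8-bis[4-(benzyloxy)-2-fluorophenyl]-3,7-dioxabicyclo[3.3.0]octane-4,8-diol (bis-lactol, anomer mixture, in ring–chain equilibrium with 12) | O1[C@@H](c2ccc(OCc3ccccc3)cc2)[C@H]4C(O)(c2ccc(OCc3ccccc3)cc2F)O[C@@H](c2ccc(OCc3ccccc3)cc2)[C@H]4C1(O)c5ccc(OCc6ccccc6)cc5F | intermediate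
12 | (2S,3S)-1,4-bis[4-(benzyloxy)-2-fluorophenyl]-2,3-bis{(R)-[4-(benzyloxy)phenyl](hydroxy)methyl}butane-1,4-dione (open-chain form, reacting as its alkoxide) | O[C@@H](c1ccc(OCc2ccccc2)cc1)[C@@H](C(=O)c1ccc(OCc2ccccc2)cc1F)[C@@H]([C@@H](O)c1ccc(OCc2ccccc2)cc1)C(=O)c1ccc(OCc2ccccc2)cc1F | intermediate
13 | (2R,3S)-7-(benzyloxy)-2-[4-(benzyloxy)phenyl]-3-{(1S,2R)-1-[4-(benzyloxy)-2-fluorobenzoyl]-2-[4-(benzyloxy)phenyl]-2-hydroxyethyl}chroman-4-one (one ring closed) | O=C1c2ccc(OCc3ccccc3)cc2O[C@@H](c2ccc(OCc3ccccc3)cc2)[C@@H]1[C@@H]([C@@H](O)c1ccc(OCc2ccccc2)cc1)C(=O)c1ccc(OCc2ccccc2)cc1F | intermediate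
14 | (2R,2'R,3S,3'S)-7,7'-bis(benzyloxy)-2,2'-bis[4-(benzyloxy)phenyl]-[3,3'-bichromane]-4,4'-dione | O=C1c2ccc(OCc3ccccc3)cc2O[C@@H](c2ccc(OCc3ccccc3)cc2)[C@@H]1[C@@H]1C(=O)c2ccc(OCc3ccccc3)cc2O[C@H]1c1ccc(OCc2ccccc2)cc1 | intermediate
15 | (2R,2'R,3S,3'S)-7,7'-dihydroxy-2,2'-bis(4-hydroxyphenyl)-[3,3'-bichromane]-4,4'-dione | O=C1c2ccc(O)cc2O[C@@H](c2ccc(O)cc2)[C@@H]1[C@@H]1C(=O)c2ccc(O)cc2O[C@H]1c1ccc(O)cc1 | target

**Step count and risks**

Total steps: 6. Longest linear sequence: 6 (1 → 3 → 5 → 8 → 11 → 14 → 15).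

Steps most likely to fail:

1. Step 5. The free β-alkoxy ketone may undergo retro-aldol cleavage and recombination, which would scramble C2 and C3. Seven-ring attack on the distal fluoroarene or base-induced reopening of the finished pyranone may also compete. The fallback sets out from 8 and changes the C–O bond-forming event from attack of a free alkoxide to reductive elimination at a metal. Dilactone 8 would be treated at −40 °C with [4-(benzyloxy)-2-chlorophenyl]magnesium chloride F1, made from 4-(benzyloxy)-1-bromo-2-chlorobenzene and i-PrMgCl·LiCl in THF at −15 °C. This should give the chloro bis-lactol F2, the 4,8-bis[4-(benzyloxy)-2-chlorophenyl] analogue of 11. Both rings would then be closed by palladium-catalysed intramolecular C–O coupling (Buchwald–Hartwig-type etherification; Pd(OAc)2, 2-(di-tert-butylphosphino)-1,1'-binaphthyl, K3PO4, toluene, 70 °C). The alkoxide is bound to palladium and the insoluble weak base keeps free alkoxide negligible. The fallback comes back to the route at 14.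

2. Step 2. The second enolisation next to a branched α-carbon may be slow, the first aldolate may lactonise onto the distal imide before the second aldol, or the anti selectivity may be poor. The fallback sets out from 3 and gives up kinetic control of C3, keeping only the auxiliary-controlled carbinol centers. A twofold Evans syn-aldol (Bu2BOTf, i-Pr2NEt, CH2Cl2, −78 → 0 °C; then 4; H2O2 work-up) should give the syn,syn diol bis-imide F3 with both carbinol centers R. Lactonisation (Et3N, DMAP) should give the exo,exo dilactone F4. Addition of aryllithium 10 as in step 4 should give bis-lactol F5, and ring closure as in step 5 should give the 2,3-cis,2'',3''-cis biflavanone F6. Base-catalysed epimerisation of the two ketone α-carbons C3 and C3'' (Et3N, MeOH–CH2Cl2, 23 °C) into the diequatorial arrangement should then give the trans,trans isomer. The fallback comes back to the route at 14.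

3. Step 4. The aryllithium may deprotonate the lactone α-carbon with β-elimination of the carboxylate, a second aryl group may add after premature lactolate opening, or LiF may be lost to an aryne. The fallback sets out from 8 and separates ring opening from C–C bond formation. Both lactones would be opened with Me3Al and MeNHOMe·HCl (CH2Cl2, 0 °C) to the bis-Weinreb amide diol F7. This would be treated with excess [4-(benzyloxy)-2-fluorophenyl]magnesium chloride F8, made from 9 and i-PrMgCl·LiCl (THF, −15 → 0 °C). The first two equivalents deprotonate the hydroxyls and the stable magnesium chelates prevent over-addition. The fallback comes back to the route at 11.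

**Further compounds**

F1 | step 5 | [4-(benzyloxy)-2-chlorophenyl]magnesium chloride | Cl[Mg]c1ccc(OCc2ccccc2)cc1Cl
F2 | step 5 | (1S,2R,5S,6R)-2,6-bis[4-(benzyloxy)phenyl]-4,8-bis[4-(benzyloxy)-2-chlorophenyl]-3,7-dioxabicyclo[3.3.0]octane-4,8-diol | O1[C@@H](c2ccc(OCc3ccccc3)cc2)[C@H]4C(O)(c2ccc(OCc3ccccc3)cc2Cl)O[C@@H](c2ccc(OCc3ccccc3)cc2)[C@H]4C1(O)c5ccc(OCc6ccccc6)cc5Cl
F3 | step 2 | (2R,3R)-2,3-bis{(R)-[4-(benzyloxy)phenyl](hydroxy)methyl}-1,4-bis[(4R)-4-benzyl-2-oxo-1,3-oxazolidin-3-yl]butane-1,4-dione (syn,syn) | O[C@@H](c1ccc(OCc2ccccc2)cc1)[C@H](C(=O)N1[C@H](Cc2ccccc2)COC1=O)[C@H]([C@@H](O)c1ccc(OCc2ccccc2)cc1)C(=O)N1[C@H](Cc2ccccc2)COC1=O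
F4 | step 2 | (1R,2R,5R,6R)-2,6-bis[4-(benzyloxy)phenyl]-3,7-dioxabicyclo[3.3.0]octane-4,8-dione (both aryl groups exo) | O1[C@@H](c2ccc(OCc3ccccc3)cc2)[C@@H]4C(=O)O[C@@H](c5ccc(OCc6ccccc6)cc5)[C@@H]4C1=O
F5 | step 2 | (1R,2R,5R,6R)-2,6-bis[4-(benzyloxy)phenyl]-4,8-bis[4-(benzyloxy)-2-fluorophenyl]-3,7-dioxabicyclo[3.3.0]octane-4,8-diol | O1[C@@H](c2ccc(OCc3ccccc3)cc2)[C@@H]4C(O)(c2ccc(OCc3ccccc3)cc2F)O[C@@H](c2ccc(OCc3ccccc3)cc2)[C@@H]4C1(O)c5ccc(OCc6ccccc6)cc5F
F6 | step 2 | (2R,2'R,3R,3'R)-7,7'-bis(benzyloxy)-2,2'-bis[4-(benzyloxy)phenyl]-[3,3'-bichromane]-4,4'-dione (cis,cis) | O=C1c2ccc(OCc3ccccc3)cc2O[C@@H](c2ccc(OCc3ccccc3)cc2)[C@H]1[C@H]1C(=O)c2ccc(OCc3ccccc3)cc2O[C@H]1c1ccc(OCc2ccccc2)cc1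
F7 | step 4 | (2S,3S)-2,3-bis{(R)-[4-(benzyloxy)phenyl](hydroxy)methyl}-N1,N4-dimethoxy-N1,N4-dimethylbutanediamide | O[C@@H](c1ccc(OCc2ccccc2)cc1)[C@@H](C(=O)N(C)OC)[C@@H]([C@@H](O)c1ccc(OCc2ccccc2)cc1)C(=O)N(C)OC
F8 | step 4 | [4-(benzyloxy)-2-fluorophenyl]magnesium chloride | Cl[Mg]c1ccc(OCc2ccccc2)cc1F
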